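## Structural features

CJ-13,103 is a 3-substituted phthalide: a benzene ring (ring A: C3a, C4, C5, C6, C7, C7a) is fused along C3a–C7a to a five-membered lactone (ring B: C1, O2, C3, C3a, C7a). Ring A carries methoxy groups at C5 and C7, so C7, C7a and C3a form a contiguous substituted edge in which the lactone carbonyl C1 is flanked by the C7 methoxy group. Both methoxy groups stand ortho or para to C7a and meta to C3a, which is the polarity of a resorcylate. C3 is the only stereocentre (S); it is benzylic, bears the lactone oxygen, and has no neighbouring stereocentre from which it could be relayed. From C3 runs an unbranched sixteen-carbon chain: eleven methylenes (C1' to C11'), a ketone (C12'), two methylenes (C13', C14') and a methyl ketone (C15', C16'). The fragile groups are the 1,4-diketone (aldol condensation in base, cyclodehydration to a furan in acid, attack by organometallic reagents), the lactone (nucleophiles, deprotonation at C3 by strong base) and the C7 methyl ether (chelation-assisted cleavage by Lewis acids). The real difficulty is threefold: the regiodefined 1,2,3,5-substitution of ring A, an isolated stereocentre between this ring and a featureless chain, and two free ketones to be carried or unveiled at the far end. The key step exploits the fact that C4–C5(OMe)–C6–C7(OMe) is a 1,3-dimethoxybutadiene and C1–C7a–C3a–C3 is a 4-oxygenated but-2-ynoate with matching donor and acceptor polarity, so ring A can be closed by cycloaddition around an existing C3 stereocentre while ring B closes in the same flask.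

## Logic of the disconnections

**15 to 14.**
- Bonds cut: the carbonyl oxygens at C12' and C15' are merged into one oxygen that bridges C12' and C15', so the 1,4-diketone of 15 becomes the 2,5-disubstituted furan ring of 14. In the forward sense the two ring C–O bonds are hydrolysed.
- Reason: the diketone is the group least compatible with organolithium, organozinc and thermal chemistry.
- Gain: two electrophilic, enolisable ketones become one aromatic ring that needs no protecting group and also supplies the nucleophile for chain assembly.
- Demand: the last step must open the furan ring in aqueous acid without touching ring B, the methyl ethers or C3.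

**14 to 3 and 11 (key disconnection).**
- Bonds cut: C3a–C4 and C7–C7a of ring A, together with the lactone bond O2–C1 of ring B.
- Reason: C4–C5–C6–C7 with its two methoxy groups is the diene carbon set of 3. C1, C7a, C3a and C3 lie in a row in 11 as ester carbon, two alkyne carbons and carbinol carbon. Donor and acceptor ends match, so the difficult edge C7–C7a–C3a is written into the polarity of the partners instead of being won by directed substitution.
- Gain: a bicyclic, tetrasubstituted arene lactone falls back to one acyclic chain compound and one eight-carbon diene. The stereochemical problem moves from a benzylic position on a crowded ring to a propargylic carbinol.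
- Demand: the forward step must add with one regiochemistry, expel the two-carbon bridge of the primary adduct 12 to aromatise to 13, and lactonise. All of this must happen thermally without touching the C3–O or C3–H bond or the furan ring.
- In one sentence: rings A and B of 14 are made together when 3 and 11 undergo cycloaddition, extrusion and lactonisation.

**11 to 8 and 9.**
- Bond cut: C3–C3a, at a stage at which C3a is still an sp carbon.
- Reason: an aldehyde and a terminal alkyne are the simplest pair that gives the carbinol, and the catalytic asymmetric version sets C3 in the step that forms the bond.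
- Gain: 9 brings C1, C7a and C3a in the final oxidation state, and 8 is achiral.
- Demand: high facial selectivity on a linear aliphatic aldehyde with little steric bias, and a nucleophile mild enough for the ester of 9.

**8 to 7.**
- Bond cut: C3–C1'.
- Reason: the future C3 is added to a terminal alkene as a one-carbon unit by hydroformylation, so no redox adjustment and no hydroxyl protection are needed.
- Gain: 7 holds only an alkene and the furan ring.
- Demand: linear selectivity and no migration of the double bond.

**7 to 4 and 5.**
- Bond cut: C11'–C12'.
- Reason: C12' is the free α-carbon of the furan ring, its most acidic position and therefore its natural nucleophilic site.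
- Gain: two commercial compounds. 4 brings C12' to C16' with both latent ketones, and 5 brings C1' to C11'.
- Demand: clean substitution at a primary bromide without elimination.

**3 to 2 to 1.**
- Bonds cut: no carbon–carbon bond. 3 is traced back by a double-bond shift to 2, and 2 by removal of two hydrogens to the arene 1.
- Reason: 1 already holds the two methoxy groups in the 1,3-relation.
- Gain: over the whole route four ring carbons of 1 end as C4 to C7 and the other two leave in step 6. In effect two CH units of a cheap arene are exchanged for C3a and C7a.
- Demand: the dearomatisation must stop at the dihydro stage, and the conjugation must proceed without loss of a methoxy group.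

## Other disconnections considered

Alternative 1: Cut C3–C3a with ring A kept intact, which is the first idea that comes to mind.
- Forward key step: an ortho-lithiated tertiary 2,4-dimethoxybenzamide would be added to 8 to give the racemic hydroxy amide A1. This would have to be oxidised to the keto amide A2, reduced again with a chiral reagent and lactonised to 14.
- The bond-forming step creates C3 without control, so the centre is made, erased and made again. That costs three operations that build nothing.
- The lithiation faces a contest between the position ortho to the amide and the position between the two methoxy groups, and the hindered tertiary amide must later be forced to leave.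
- From 8 this path needs four steps plus the amide synthesis. The chosen plan needs two, and it sets C3 in the step that forms the C3–C3a bond.

Alternative 2: Cut O2–C1 and C3–H.
- Forward key step: the keto aldehyde A3 would be isomerised to 14 by enantioselective intramolecular ketone hydroacylation with a cationic complex of monovalent rhodium, for example [Rh(cod)2]BF4, and a chiral bisphosphine. The sequence is oxidative addition into the formyl C–H bond, insertion of the ketone into Rh–H, and C–O reductive elimination.
- The step sets C3 and closes ring B with full atom economy. It leaves the whole 1,2,3,5-substituted ring A to be assembled beforehand by stepwise substitution, with a formyl group placed between a methoxy group and a deactivating acyl group.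
- That doubly flanked formyl group is the worst case for the mechanism, because a crowded acyl rhodium hydride has time to decarbonylate.
- In terms of bonds formed this is the classical ketone reduction and lactonisation in another guise, and it gains no simplification at ring A.

Alternative 3: Cut C3–C3a and C1–C7a.
- Forward key step: the carbamate A4, deprotonated next to oxygen with s-BuLi and sparteine, would add to the aryne A5 at the aryne carbon remote from the methoxy group. The resulting aryllithium, ortho to that methoxy group, would attack the carbamoyl carbon and close ring B after expulsion of the amide leaving group. This is a formal [3+2] annulation in which the carbamate carbonyl becomes C1.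
- The regiochemistry fits the target and two ring bonds would form at once.
- Whether an α-oxygenated alkyllithium attacks an aryne with retention or inversion cannot be derived safely from the mechanism.
- A5 would have to be generated beside a basic, configurationally delicate organolithium that is easily lost by proton transfer.
- The furan mask is ruled out because furans trap arynes by [4+2] cycloaddition, so A4 needs two ketals and the steps to put them on and take them off. A stoichiometric chiral diamine is also required.
- More risk would buy no shorter route.

Key step: step 6

Assumption: the chain in the SMILES is read as eleven CH2 groups between C3 and the first ketone, and the [C@H] descriptor corresponds to S at C3 (O2 > C3a > C1' > H).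

## Steps

Step 1
Reactants: 1 1,3-dimethoxybenzene
Product: 2 1,5-dimethoxycyclohexa-1,4-diene
Conditions: Li, t-BuOH, NH3(l)/THF, −78 to −33 °C; then H2O
Reagents that add atoms: none
Why: Birch reduction; the radical anion and the derived anion are protonated at the two ring positions that leave both methoxy groups on double bonds, so the unconjugated bis-enol ether should form and resist further reduction. No stereocentre is made.

Step 2
Reactants: 2 1,5-dimethoxycyclohexa-1,4-diene
Product: 3 1,3-dimethoxycyclohexa-1,3-diene
Conditions: KOt-Bu (0.3 equiv), DMSO, rt; distil
Reagents that add atoms: none
Why: Base-mediated prototropic conjugation of a Birch diene; deprotonation of the CH2 flanked by both enol ether carbons puts the charge on carbons free of oxygen, and reprotonation at a terminus of the pentadienyl anion gives the conjugated isomer. Residual 2 is a spectator in step 6, so an equilibrium mixture rich in 3 can be used.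

Step 3
Reactants: 4 2-methylfuran; 5 11-bromoundec-1-ene
Product: 7 2-methyl-5-(undec-10-en-1-yl)furan, via 5-methyl-2-furyllithium 6 (not isolated)
Conditions: 4, n-BuLi, THF, 0 °C to rt; then 5, DMPU, 0 °C to rt
Reagents that add atoms: none
Why: α-Lithiation of the furan at its only free α-position, followed by SN2 alkylation with a primary bromide. The terminal alkene is inert to the furyllithium.

Step 4
Reactants: 7 2-methyl-5-(undec-10-en-1-yl)furan
Product: 8 12-(5-methylfuran-2-yl)dodecanal
Conditions: Rh(acac)(CO)2 (0.5 mol %), Xantphos (2 mol %), CO/H2 (1:1, 20 bar), toluene, 80 °C
Reagents that add atoms: carbon monoxide, [C-]#[O+]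
Why: Linear-selective hydroformylation; the wide-bite-angle diphosphine on the rhodium hydride favours anti-Markovnikov insertion of the terminal alkene, so the new formyl carbon (the future C3) should end at the chain terminus. The 2,5-dialkylfuran does not insert under these mild conditions.

Step 5
Reactants: 8 12-(5-methylfuran-2-yl)dodecanal; 9 methyl propiolate
Product: 11 methyl (4S)-4-hydroxy-15-(5-methylfuran-2-yl)pentadec-2-ynoate, via ethyl(3-methoxy-3-oxoprop-1-ynyl)zinc 10 (not isolated)
Conditions: 9 (4 equiv), Et2Zn (4 equiv), (R)-BINOL (40 mol %), HMPA (2 equiv), CH2Cl2, rt; Ti(Oi-Pr)4 (1 equiv); then 8, rt; aq NH4Cl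
Reagents that add atoms: none
Why: Catalytic asymmetric alkynylation of an aldehyde (BINOL–titanium-mediated alkynylzinc addition), a known reaction of alkyl propiolates with linear aliphatic aldehydes. In this catalyst family the S ligand delivers carbon nucleophiles to the Si face, so the (R)-BINOLate titanium complex should expose the Re face of 8 to 10 and give the S carbinol (OH > alkynyl > alkyl > H); both ligand antipodes are commercial. The furan is inert, and ester exchange with isopropoxide would be harmless because the alkoxy group is lost in step 6.

Step 6
Reactants: 3 1,3-dimethoxycyclohexa-1,3-diene; 11 methyl (4S)-4-hydroxy-15-(5-methylfuran-2-yl)pentadec-2-ynoate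
Product: 14 (3S)-5,7-dimethoxy-3-[11-(5-methylfuran-2-yl)undecyl]isobenzofuran-1(3H)-one, via bicyclo[2.2.2]octadiene cycloadduct 12 (not isolated), via ortho-hydroxyalkyl benzoate 13 (not isolated)
Conditions: 3 (5 equiv), BHT (1 mol %), mesitylene, sealed tube, 140 °C then 190 °C
Reagents that add atoms: none
Why: Alder–Rickert reaction, that is a Diels–Alder cycloaddition followed by retro-Diels–Alder loss of ethylene, which is the known way from alkoxycyclohexa-1,3-dienes and alk-2-ynoates to resorcylate esters. Diene 3 adds across the triple bond of 11 in a concerted but asynchronous [4+2] step to give 12, and above about 170 °C 12 expels its saturated two-carbon bridge as ethylene in a cycloreversion driven by aromatisation and escape of the gas, so the sequence is irreversible and ends in 13. Ring A is closed by the intermolecular [4+2] cycloaddition (bonds C3a–C4 and C7–C7a). Ring B is closed by 5-exo-trig attack of the C3 hydroxyl on the ortho ester carbonyl with loss of methanol (bond O2–C1), which should be fast at this temperature because both groups are held in one plane on adjacent ring atoms. The selectivity that matters is regiochemical: both methoxy groups of 3 push electron density to the unsubstituted diene terminus, the ester of 11 makes the alkyne carbon bearing the carbinol the electrophilic one, these two atoms bond ahead of the others, and the methoxy-bearing terminus therefore ends next to the ester carbon, which is the 5,7-dimethoxy pattern; the steric demand of the branched carbinol carbon points the same way. No lasting stereocentre is made: the bridgehead centres of 12 arise as a mixture and vanish on aromatisation, while none of the four bonds at C3 is broken, so the S configuration of 11 is carried into 14. The furan should stay out because 3 is the far better donor and is used in excess, and because any furan–alkyne adduct reverts at this temperature whereas ethylene loss does not. Acids and amine bases are kept out so that 3 is not hydrolysed and 11 does not isomerise to the achiral 4-oxoalk-2-enoate.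

Step 7
Reactants: 14 (3S)-5,7-dimethoxy-3-[11-(5-methylfuran-2-yl)undecyl]isobenzofuran-1(3H)-one
Product: 15 (3S)-3-(12,15-dioxohexadecyl)-5,7-dimethoxyisobenzofuran-1(3H)-one (CJ-13,103)
Conditions: H2SO4 (cat.), AcOH/H2O (4:1), 100 °C
Reagents that add atoms: water, O
Why: Acid-catalysed hydrolytic opening of a 2,5-dialkylfuran (reverse Paal–Knorr reaction): ring protonation, addition of water and ring opening give the 1,4-diketone, favoured by the large excess of water. The closed phthalide is the stable form in acid, and the C3–O2 bond should not ionise because both methoxy groups are meta to C3a and the C1 carbonyl is ortho to it, so the S centre is kept.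

## Compound list

1 | 1,3-dimethoxybenzene | COc1cccc(OC)c1 | starting material
2 | 1,5-dimethoxycyclohexa-1,4-diene | COC1=CCC=C(OC)C1 | intermediate
3 | 1,3-dimethoxycyclohexa-1,3-diene | COC1=CC(OC)=CCC1 | intermediate
4 | 2-methylfuran | Cc1ccco1 | starting material
5 | 11-bromoundec-1-ene | C=CCCCCCCCCCBr | starting material
6 | 5-methyl-2-furyllithium | [Li]c1ccc(C)o1 | intermediate
7 | 2-methyl-5-(undec-10-en-1-yl)furan | C=CCCCCCCCCCc1ccc(C)o1 | intermediate
8 | 12-(5-methylfuran-2-yl)dodecanal | O=CCCCCCCCCCCCc1ccc(C)o1 | intermediate
9 | methyl propiolate | C#CC(=O)OC | starting material
10 | ethyl(3-methoxy-3-oxoprop-1-ynyl)zinc | CC[Zn]C#CC(=O)OC | intermediate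
11 | methyl (4S)-4-hydroxy-15-(5-methylfuran-2-yl)pentadec-2-ynoate | COC(=O)C#C[C@@H](O)CCCCCCCCCCCc1ccc(C)o1 | intermediate
12 | methyl 3-[(1S)-1-hydroxy-12-(5-methylfuran-2-yl)dodecyl]-1,5-dimethoxybicyclo[2.2.2]octa-2,5-diene-2-carboxylate (bridgeheads as a mixture) | COC(=O)C1=C([C@@H](O)CCCCCCCCCCCc2ccc(C)o2)C2CCC1(OC)C=C2OC | intermediate
13 | methyl 2-[(1S)-1-hydroxy-12-(5-methylfuran-2-yl)dodecyl]-4,6-dimethoxybenzoate | COC(=O)c1c(OC)cc(OC)cc1[C@@H](O)CCCCCCCCCCCc1ccc(C)o1 | intermediate
14 | (3S)-5,7-dimethoxy-3-[11-(5-methylfuran-2-yl)undecyl]isobenzofuran-1(3H)-one | COc1cc(OC)c2c(c1)[C@H](CCCCCCCCCCCc1ccc(C)o1)OC2=O | intermediate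
15 | (3S)-3-(12,15-dioxohexadecyl)-5,7-dimethoxyisobenzofuran-1(3H)-one (CJ-13,103) | COc1cc(OC)c2c(c1)[C@H](CCCCCCCCCCCC(=O)CCC(C)=O)OC2=O | target

## Step count and least certain steps

Total step count: 7. Longest linear sequence: 5 steps (steps 3, 4, 5, 6 and 7, from 4 and 5). The diene branch (steps 1 and 2) joins at step 6.

**Step 6 (key step).** The alkyne of 11 is disubstituted and activated by one ester only, so the cycloaddition may be slow. During long heating the diene can be lost by dimerisation, by hydrolysis through adventitious water, or by aromatisation through loss of methanol. The propargylic carbinol can also drift by trace-base-induced redox isomerisation, which would erase C3. Incomplete extrusion or lactonisation is of less concern, since more heat or the acid of step 7 pushes both.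

The fallback gives up the benzannulation and forms the C3–C1' bond on a preformed ring A. It sets out from 7 and comes back at 14. 2,4-Dimethoxybenzoyl chloride and diethylamine give N,N-diethyl-2,4-dimethoxybenzamide F1. Amide-directed ortho-lithiation of F1 (s-BuLi, TMEDA, THF, −78 °C) and a DMF quench give N,N-diethyl-2-formyl-4,6-dimethoxybenzamide F2. Hydroboration of 7 with Et2BH gives diethyl[11-(5-methylfuran-2-yl)undecyl]borane F3, and boron–zinc exchange with Et2Zn gives bis[11-(5-methylfuran-2-yl)undecyl]zinc F4. Addition of F4 to F2 under Ti(Oi-Pr)4 and catalytic (1R,2R)-1,2-bis(trifluoromethanesulfonamido)cyclohexane should give N,N-diethyl-2-[(1S)-1-hydroxy-12-(5-methylfuran-2-yl)dodecyl]-4,6-dimethoxybenzamide F5. F5 lactonises to 14 on warming with p-TsOH in toluene.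

**Step 5.** The most likely problems are erosion of enantioselectivity by uncatalysed background addition of 10 to an unhindered aldehyde, competing ethyl transfer from Et2Zn, and oligomerisation of the propiolate.

The fallback separates bond formation from stereocontrol. It sets out from 8 and comes back at 11. Compound 9 is deprotonated with LiHMDS at −78 °C and added to 8 to give racemic methyl 4-hydroxy-15-(5-methylfuran-2-yl)pentadec-2-ynoate F6. Dess–Martin periodinane oxidises F6 to methyl 15-(5-methylfuran-2-yl)-4-oxopentadec-2-ynoate F7. Midland reduction of F7 with (S)-Alpine-Borane, for which alkynyl ketones bearing an ester are especially good substrates, should give 11.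

**Step 2.** Conjugation may stop at an unfavourable equilibrium. Over-isomerisation may place a methoxy group on an sp3 carbon, followed by loss of methanol and rearomatisation. The enol ethers may also hydrolyse on handling.

The fallback takes the diene from the carbonyl oxidation level instead of from an arene. It sets out from 11 and comes back at 14. Commercial 3-methoxycyclohex-2-en-1-one is deprotonated at the α'-position (LDA, THF, −78 °C) and silylated (TMSCl) to give 1-methoxy-3-(trimethylsilyloxy)cyclohexa-1,3-diene F8. Under the conditions of step 6, followed by a mild desilylating work-up, F8 should convert 11 into (3S)-5-hydroxy-7-methoxy-3-[11-(5-methylfuran-2-yl)undecyl]isobenzofuran-1(3H)-one F9. Methylation of F9 (MeI, K2CO3, acetone) gives 14.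

**Step 4.** Migration of the double bond into the chain and formation of the branched aldehyde would give isomers of nearly the same polarity as 8 that are hard to remove.

The fallback buys the twelfth carbon instead of adding it. It sets out from 4 (through 6) and comes back at 8. Two equivalents of 6, the first spent on the hydroxyl group, are alkylated with 12-bromododecan-1-ol to give 12-(5-methylfuran-2-yl)dodecan-1-ol F10, and Swern oxidation of F10 gives 8.

**Step 7.** Ring opening is an equilibrium with Paal–Knorr cyclodehydration, and the lipophilic substrate may dissolve poorly in aqueous acid. Prolonged heating may also start acid-catalysed intramolecular aldol condensation of the diketone.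

The fallback replaces hydrolysis by an oxidation–reduction pair. It sets out from 14 and comes back at 15. mCPBA (CH2Cl2, 0 °C) opens the furan oxidatively to (3S)-3-[(13Z)-12,15-dioxohexadec-13-en-1-yl]-5,7-dimethoxyisobenzofuran-1(3H)-one F11. Conjugate reduction of the enedione with Zn in AcOH at rt gives 15.

## Further compounds

F1 | step 6 | N,N-diethyl-2,4-dimethoxybenzamide | CCN(CC)C(=O)c1ccc(OC)cc1OC
F2 | step 6 | N,N-diethyl-2-formyl-4,6-dimethoxybenzamide | CCN(CC)C(=O)c1c(OC)cc(OC)cc1C=O
F3 | step 6 | diethyl[11-(5-methylfuran-2-yl)undecyl]borane | CCB(CC)CCCCCCCCCCCc1ccc(C)o1
F4 | step 6 | bis[11-(5-methylfuran-2-yl)undecyl]zinc | Cc1ccc(CCCCCCCCCCC[Zn]CCCCCCCCCCCc2ccc(C)o2)o1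
F5 | step 6 | N,N-diethyl-2-[(1S)-1-hydroxy-12-(5-methylfuran-2-yl)dodecyl]-4,6-dimethoxybenzamide | CCN(CC)C(=O)c1c(OC)cc(OC)cc1[C@@H](O)CCCCCCCCCCCc1ccc(C)o1
F6 | step 5 | methyl 4-hydroxy-15-(5-methylfuran-2-yl)pentadec-2-ynoate (racemic) | COC(=O)C#CC(O)CCCCCCCCCCCc1ccc(C)o1
F7 | step 5 | methyl 15-(5-methylfuran-2-yl)-4-oxopentadec-2-ynoate | COC(=O)C#CC(=O)CCCCCCCCCCCc1ccc(C)o1
F8 | step 2 | 1-methoxy-3-(trimethylsilyloxy)cyclohexa-1,3-diene | COC1=CC(O[Si](C)(C)C)=CCC1
F9 | step 2 | (3S)-5-hydroxy-7-methoxy-3-[11-(5-methylfuran-2-yl)undecyl]isobenzofuran-1(3H)-one | Oc1cc(OC)c2c(c1)[C@H](CCCCCCCCCCCc1ccc(C)o1)OC2=O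
F10 | step 4 | 12-(5-methylfuran-2-yl)dodecan-1-ol | OCCCCCCCCCCCCc1ccc(C)o1
F11 | step 7 | (3S)-3-[(13Z)-12,15-dioxohexadec-13-en-1-yl]-5,7-dimethoxyisobenzofuran-1(3H)-one | COc1cc(OC)c2c(c1)[C@H](CCCCCCCCCCCC(=O)/C=C\C(C)=O)OC2=O
A1 | alternative 1 | N,N-diethyl-2-[1-hydroxy-12-(5-methylfuran-2-yl)dodecyl]-4,6-dimethoxybenzamide (racemic) | CCN(CC)C(=O)c1c(OC)cc(OC)cc1C(O)CCCCCCCCCCCc1ccc(C)o1
A2 | alternative 1 | N,N-diethyl-2,4-dimethoxy-6-[12-(5-methylfuran-2-yl)dodecanoyl]benzamide | CCN(CC)C(=O)c1c(OC)cc(OC)cc1C(=O)CCCCCCCCCCCc1ccc(C)o1
A3 | alternative 2 | 2,4-dimethoxy-6-[12-(5-methylfuran-2-yl)dodecanoyl]benzaldehyde | O=Cc1c(OC)cc(OC)cc1C(=O)CCCCCCCCCCCc1ccc(C)o1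
A4 | alternative 3 | 12-{2-[2-(2-methyl-1,3-dioxolan-2-yl)ethyl]-1,3-dioxolan-2-yl}dodecyl N,N-diisopropylcarbamate | CC(C)N(C(C)C)C(=O)OCCCCCCCCCCCCC1(CCC2(C)OCCO2)OCCO1
A5 | alternative 3 | 3,5-dimethoxybenzyne (1,2-didehydro-3,5-dimethoxybenzene) | COC1=CC(OC)=CC#C1
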